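**Plan**

1. Numbering used throughout (tuberostemonine type): pyrrole C1–C2–C3–N4–C9a; azepine N4–C5–C6–C7–C8–C9–C9a; cyclohexene C9a–C1–C12–C11–C10–C9; fused lactone O–C11–C12–C13(Me)–C14(=O); ethyl C16–C17 on C10; pendant lactone O–C18–C19–C20(Me)–C21(=O) on C3.
2. Retrosynthesis: C20–Me and C10–Et are traced back to C20=CH2 and C10–CH=CH2 (from C10–CHO). C9–C9a and C10–C11 are then cut together (retro-[4+2]), which opens the azepine and the cyclohexene in one stroke. Further cuts: C9=C10 (cross-metathesis), C18–C19 (allylation/lactonisation), C1–C12 (Suzuki–Miyaura coupling), N4–C5 (N-alkylation).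
3. Enabling feature: the pyrrole bond C1=C9a and the enol-ether bond C11=C12 of the furanone ring, once that ring is held as its 2-siloxyfuran, are joined through C1–C12 into a 1-oxy-4-amino diene (O–C11=C12–C1=C9a–N4). N4 sits on the diene terminus C9a, so a four-carbon chain C5–C8 on N4 holds the enal bond C9=C10 over the diene; the azepine closes as the tether ring and the cyclohexene as the cycloadduct ring.
4. Forward order: pyrrole and furanone rings are bought; C1–C12 coupling; pendant lactone ring; then cyclohexene and azepine together in the key step. No ring is closed afterwards. The helpers (silyl group, formyl group, exocyclic methylene) are removed in the key step and the last two steps.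
5. Stereochemistry: C18 from a chiral chromium allylation catalyst; C9 from a chiral imidazolidinone (iminium) catalyst; C10 and C11 from the E-enal and the endo mode of the cycloaddition; C12 and C13 from convex-face protonation as pyrrole and lactone re-form; C20 from hydrogenation anti to the pyrrole.

Key step: step 7

Assumption: α-methyltetronic acid is taken as purchasable (otherwise two steps from ethyl 2-methylacetoacetate). The two catalyst enantiomers are chosen from the accepted facial models and would be confirmed on the first chiral intermediates.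

**Route**

Step 1
Reactants: 1 4-bromo-1H-pyrrole-2-carbaldehyde; 2 6-bromohex-1-ene
Product: 3 4-bromo-1-(hex-5-en-1-yl)-1H-pyrrole-2-carbaldehyde
Conditions: K2CO3, DMF, 60 °C
Reagents that add atoms: none
Why: SN2 N-alkylation of the pyrrolide anion, which the 2-formyl group makes easy to form, installs N4–C5 and the chain C5–C9.

Step 2
Reactants: 4 4-hydroxy-3-methylfuran-2(5H)-one (α-methyltetronic acid)
Product: 5 4-methyl-5-oxo-2,5-dihydrofuran-3-yl trifluoromethanesulfonate
Conditions: Tf2O, iPr2NEt, CH2Cl2, −78 °C
Reagents that add atoms: trifluoromethanesulfonic anhydride, O=S(=O)(OS(=O)(=O)C(F)(F)F)C(F)(F)F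
Why: O-sulfonylation of the vinylogous acid gives the vinyl triflate needed as the coupling electrophile.

Step 3
Reactants: 3 4-bromo-1-(hex-5-en-1-yl)-1H-pyrrole-2-carbaldehyde; 5 4-methyl-5-oxo-2,5-dihydrofuran-3-yl trifluoromethanesulfonate
Product: 7 1-(hex-5-en-1-yl)-4-(4-methyl-5-oxo-2,5-dihydrofuran-3-yl)-1H-pyrrole-2-carbaldehyde, via pinacol boronate 6 (not isolated)
Conditions: B2pin2, KOAc, Pd(dppf)Cl2 (3 mol %), 1,4-dioxane, 90 °C; then 5, K3PO4, H2O, 60 °C
Reagents that add atoms: none
Why: Miyaura borylation of the bromopyrrole followed in the same flask by Suzuki–Miyaura coupling with the tetronate triflate should form the C1–C12 bond.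

Step 4
Reactants: 7 1-(hex-5-en-1-yl)-4-(4-methyl-5-oxo-2,5-dihydrofuran-3-yl)-1H-pyrrole-2-carbaldehyde; 8 ethyl 2-(bromomethyl)acrylate
Product: 10 (5S)-5-[1-(hex-5-en-1-yl)-4-(4-methyl-5-oxo-2,5-dihydrofuran-3-yl)-1H-pyrrol-2-yl]-3-methylideneoxolan-2-one, via trimethylsilyl ether 9 (not isolated)
Conditions: CrCl2 (10 mol %), chiral 1,8-bis(oxazolinyl)carbazole ligand (12 mol %, the enantiomer that directs attack on the Si face of the aldehyde), Mn, TMSCl, iPr2NEt (cat.), THF, rt; then TBAF, THF, 0 °C
Reagents that add atoms: none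
Why: Catalytic asymmetric Nozaki–Hiyama–Kishi-type 2-(alkoxycarbonyl)allylation should add the allylchromium species to the Si face of the formyl group inside the chiral ligand sphere (C18 S), and fluoride then frees the alkoxide, which closes the α-methylene-γ-butyrolactone.

Step 5
Reactants: 10 (5S)-5-[1-(hex-5-en-1-yl)-4-(4-methyl-5-oxo-2,5-dihydrofuran-3-yl)-1H-pyrrol-2-yl]-3-methylideneoxolan-2-one
Product: 11 (5S)-5-[1-(hex-5-en-1-yl)-4-{4-methyl-5-[tri(propan-2-yl)silyloxy]furan-3-yl}-1H-pyrrol-2-yl]-3-methylideneoxolan-2-one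
Conditions: TIPSOTf, Et3N, CH2Cl2, 0 °C
Reagents that add atoms: triisopropylsilyl trifluoromethanesulfonate, CC(C)[Si](OS(=O)(=O)C(F)(F)F)(C(C)C)C(C)C
Why: Soft enolisation (O-silylation and loss of the acidic C11 proton) should turn the butenolide into the aromatic 2-siloxyfuran, while the pendant lactone has no comparably acidic proton.

Step 6
Reactants: 11 (5S)-5-[1-(hex-5-en-1-yl)-4-{4-methyl-5-[tri(propan-2-yl)silyloxy]furan-3-yl}-1H-pyrrol-2-yl]-3-methylideneoxolan-2-one; 12 (E)-but-2-enal (crotonaldehyde)
Product: 13 (2E)-7-{2-[(2S)-4-methylidene-5-oxooxolan-2-yl]-4-{4-methyl-5-[tri(propan-2-yl)silyloxy]furan-3-yl}-1H-pyrrol-1-yl}hept-2-enal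
Conditions: second-generation Hoveyda–Grubbs catalyst (5 mol %), 12 (5 equiv), CH2Cl2, 40 °C
Reagents that add atoms: none
Why: Olefin cross-metathesis of the terminal alkene with excess crotonaldehyde should give the E-enal C9=C10 with loss of propene, the hindered exocyclic methylene and the furan bonds reacting far more slowly.

Step 7
Reactants: 13 (2E)-7-{2-[(2S)-4-methylidene-5-oxooxolan-2-yl]-4-{4-methyl-5-[tri(propan-2-yl)silyloxy]furan-3-yl}-1H-pyrrol-1-yl}hept-2-enal
Product: 15 pentacyclic aldehyde (9R,10R,11S,12S,13S,18S): the target skeleton carrying CHO in place of the C10 ethyl group and =CH2 in place of the C20 methyl group, via silyl ketene acetal cycloadduct 14 (not isolated)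
Conditions: (2S,5S)-5-benzyl-2-tert-butyl-3-methylimidazolidin-4-one (20 mol %), 2,4-dinitrobenzoic acid (20 mol %), H2O (2 equiv), CH2Cl2 (0.01 M), −40 °C
Reagents that add atoms: none
Why: Proposed new method: the amine salt turns the enal into an E-iminium ion, pyrrole C9a attacks C9 and the enamine carbon C10 closes on C11 of the furan-stabilised cation, i.e. a concerted but asynchronous (or closely coupled two-stage) [4+2] cycloaddition across the diene O–C11=C12–C1=C9a; hydrolysis of the iminium ion gives 14, whose silyl ketene acetal is protonated at C13 with loss of the silyl group and whose C9a proton moves to C12, which restores the pyrrole and unveils the lactone. The closest known reaction types are the amine-catalysed Diels–Alder reactions of vinylindoles with enals, the amine-catalysed Friedel–Crafts alkylation of pyrroles and Mukaiyama–Michael addition of 2-siloxyfurans with enals, and intramolecular Diels–Alder reactions of vinyl-heteroarenes; new is a diene made of one C=C bond from each of two heteroarenes. Both rings close in this one event: the azepine as the tether ring (7-exo attack of C9a on C9, bond C9–C9a) and the cyclohexene as the cycloadduct ring (bond C10–C11). C9 is set by the catalyst, whose benzyl group should shield the Si face of C9 so that C9a adds to the Re face (R); C10 follows from the E-enal (formyl trans to C8) and is epimerisable through the enamine towards the equatorial target configuration; C11 follows from the suprafacial endo mode with the tether exo (formyl cis to the ring oxygen); C12 and C13 come from protonation on the convex face anti to C10, which gives the cis-fused lactone with the C13 methyl on the concave face. The step needs attack by pyrrole C9a and not by furan C11 on the iminium ion, which the tether length secures (seven- against ten-membered ring), and it needs ring closure at C11 to outrun simple loss of the C9a proton, which the oxocarbenium character of C11 and the six-membered closure should favour; high dilution suppresses intermolecular Mukaiyama–Michael addition.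

Step 8
Reactants: 15 pentacyclic aldehyde (9R,10R,11S,12S,13S,18S)
Product: 16 pentacyclic diene (9R,10R,11R,12S,13S,18S): the target skeleton carrying CH=CH2 on C10 and =CH2 on C20
Conditions: Ph3PCH3Br, KN(SiMe3)2, THF, −78 to 0 °C
Reagents that add atoms: methyltriphenylphosphonium bromide, C[P+](c1ccccc1)(c1ccccc1)c1ccccc1.[Br-]
Why: Wittig methylenation of the aldehyde at low temperature with a near-stoichiometric ylide should add C17 without touching the base-sensitive centres C10 and C13.

Step 9
Reactants: 16 pentacyclic diene (9R,10R,11R,12S,13S,18S)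
Product: 17 bisdehydroneotuberostemonine (9R,10R,11R,12S,13S,18S,20S)
Conditions: H2 (1 atm), Rh/Al2O3 (5 wt %), EtOAc, rt
Reagents that add atoms: none
Why: Heterogeneous hydrogenation should saturate the vinyl group to the C10 ethyl group and add hydrogen to the exocyclic methylene from the face opposite the pyrrole on C18, setting C20 (S) with the methyl cis to the pyrrole; Rh/Al2O3 is chosen to avoid hydrogenolysis of the pyrrolyl C18–O bond.

**Compound list**

1 | 4-bromo-1H-pyrrole-2-carbaldehyde | O=Cc1cc(Br)c[nH]1 | starting material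
2 | 6-bromohex-1-ene | C=CCCCCBr | starting material
3 | 4-bromo-1-(hex-5-en-1-yl)-1H-pyrrole-2-carbaldehyde | O=Cc1cc(Br)cn1CCCCC=C | intermediate
4 | 4-hydroxy-3-methylfuran-2(5H)-one (α-methyltetronic acid) | CC1=C(O)COC1=O | starting material
5 | 4-methyl-5-oxo-2,5-dihydrofuran-3-yl trifluoromethanesulfonate | CC1=C(OS(=O)(=O)C(F)(F)F)COC1=O | intermediate
6 | 1-(hex-5-en-1-yl)-4-(4,4,5,5-tetramethyl-1,3,2-dioxaborolan-2-yl)-1H-pyrrole-2-carbaldehyde | O=Cc1cc(B2OC(C)(C)C(C)(C)O2)cn1CCCCC=C | intermediate (not isolated)
7 | 1-(hex-5-en-1-yl)-4-(4-methyl-5-oxo-2,5-dihydrofuran-3-yl)-1H-pyrrole-2-carbaldehyde | O=Cc1cc(C2=C(C)C(=O)OC2)cn1CCCCC=C | intermediate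
8 | ethyl 2-(bromomethyl)acrylate | C=C(CBr)C(=O)OCC | starting material
9 | ethyl (4S)-4-[1-(hex-5-en-1-yl)-4-(4-methyl-5-oxo-2,5-dihydrofuran-3-yl)-1H-pyrrol-2-yl]-2-methylidene-4-[(trimethylsilyl)oxy]butanoate | C=CCCCCn1cc(C2=C(C)C(=O)OC2)cc1[C@@H](O[Si](C)(C)C)CC(=C)C(=O)OCC | intermediate (not isolated)
10 | (5S)-5-[1-(hex-5-en-1-yl)-4-(4-methyl-5-oxo-2,5-dihydrofuran-3-yl)-1H-pyrrol-2-yl]-3-methylideneoxolan-2-one | C=CCCCCn1cc(C2=C(C)C(=O)OC2)cc1[C@@H]3CC(=C)C(=O)O3 | intermediate
11 | (5S)-5-[1-(hex-5-en-1-yl)-4-{4-methyl-5-[tri(propan-2-yl)silyloxy]furan-3-yl}-1H-pyrrol-2-yl]-3-methylideneoxolan-2-one | C=CCCCCn1cc(-c2coc(O[Si](C(C)C)(C(C)C)C(C)C)c2C)cc1[C@@H]3CC(=C)C(=O)O3 | intermediate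
12 | (E)-but-2-enal (crotonaldehyde) | C/C=C/C=O | starting material
13 | (2E)-7-{2-[(2S)-4-methylidene-5-oxooxolan-2-yl]-4-{4-methyl-5-[tri(propan-2-yl)silyloxy]furan-3-yl}-1H-pyrrol-1-yl}hept-2-enal | O=C/C=C/CCCCn1cc(-c2coc(O[Si](C(C)C)(C(C)C)C(C)C)c2C)cc1[C@@H]3CC(=C)C(=O)O3 | intermediate
14 | primary cycloadduct: 9a-H dihydropyrrole with exocyclic C1=C12 bond, C13=C14 silyl ketene acetal, C10 formyl group, trans-fused azepine, 20-methylidene pendant lactone | O=C[C@H]1[C@H]2OC(O[Si](C(C)C)(C(C)C)C(C)C)=C(C)C2=C5C=C([C@@H]4CC(=C)C(=O)O4)N3[C@H]5[C@@H]1CCCC3 | intermediate (not isolated)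
15 | pentacyclic aldehyde (9R,10R,11S,12S,13S,18S): target skeleton with CHO on C10 and =CH2 on C20 | O=C[C@H]1[C@H]2OC(=O)[C@@H](C)[C@H]2c2cc([C@@H]3CC(=C)C(=O)O3)n3c2[C@@H]1CCCC3 | intermediate
16 | pentacyclic diene (9R,10R,11R,12S,13S,18S): target skeleton with CH=CH2 on C10 and =CH2 on C20 | C=C[C@H]1[C@H]2OC(=O)[C@@H](C)[C@H]2c2cc([C@@H]3CC(=C)C(=O)O3)n3c2[C@@H]1CCCC3 | intermediate
17 | bisdehydroneotuberostemonine (9R,10R,11R,12S,13S,18S,20S) | CC[C@H]1[C@H]2OC(=O)[C@@H](C)[C@H]2c2cc([C@@H]3C[C@H](C)C(=O)O3)n3c2[C@@H]1CCCC3 | target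

**Step count**

Total: 9 steps. Longest linear sequence: 8 steps (1 → 3 → 7 → 10 → 11 → 13 → 15 → 16 → 17; the triflate 5 is made in a one-step branch).

**Steps most likely to fail**

Step 7 (labelled step). The first adduct may lose its C9a proton before the C10–C11 bond forms, so that only the azepine closes and the siloxyfuran is regenerated. The siloxyfuran may also attack the iminium ion of a second molecule, and facial control by the catalyst may be incomplete. The fallback uses known reaction types, sets out from 10 and returns to the route at 17. The furanone of 10 is deprotonated at C11 with LiN(SiMe3)2 (THF, −78 °C) and the furanolate is sulfenylated at C13 with S-phenyl benzenethiosulfonate (deconjugative α-sulfenylation of a butenolide dienolate). This gives the α-phenylsulfanyl enol lactone F1, in which the C11=C12 enol-ester bond is locked next to the pyrrole without any silyl group. Cross-metathesis with crotonaldehyde as in step 6 gives the sulfide enal F2. An intramolecular Diels–Alder reaction of this 3-vinylpyrrole-type 1-acyloxy diene with the tethered enal (same imidazolidinone salt, or toluene at 110 °C), followed by the proton shift from C9a to C12, gives the pentacyclic sulfide aldehyde F3. Wittig methylenation as in step 8 gives the vinyl sulfide F4. Raney Ni under H2 (EtOH, rt) then removes the sulfur with hydrogen delivered to C13 from the convex face and saturates both alkenes, giving 17.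

Step 6. The siloxyfuran may be protodesilylated or may deactivate the ruthenium carbene during the metathesis, and the exocyclic methylene of the pendant lactone may enter cross-metathesis. The fallback reverses the order of the two operations, sets out from 10 and returns at 13. Cross-metathesis of the robust butenolide 10 with crotonaldehyde (same catalyst) gives the butenolide enal F5. Chemoselective soft enolisation (TIPSOTf 1.05 equiv, Et3N, CH2Cl2, −78 °C) then silylates only the far more acidic butenolide and gives 13.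

Step 4. The aldehyde is a vinylogous amide and may react sluggishly with the allylchromium species, and facial selectivity with this heteroaryl aldehyde may be poor. The fallback sets C18 by asymmetric reduction instead of asymmetric C–C bond formation, sets out from 7 and returns at 10. Barbier allylation of 7 with 8 and In (THF/H2O, rt) gives the racemic hydroxy ester F6. MnO2 (CH2Cl2, rt) oxidises the pyrrolyl carbinol to the keto ester F7. Corey–Bakshi–Shibata reduction with the (R)-configured B-methyl oxazaborolidine and catecholborane (toluene, −78 °C) should give the (S)-hydroxy ester F8. NaH (cat., THF, 0 °C) closes the lactone to give 10.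

**Further compounds**

F1 | step 7 | (5S)-5-{1-(hex-5-en-1-yl)-4-[4-methyl-5-oxo-4-(phenylsulfanyl)-4,5-dihydrofuran-3-yl]-1H-pyrrol-2-yl}-3-methylideneoxolan-2-one (both configurations at the sulfide carbon) | C=CCCCCn1cc(C2=COC(=O)C2(C)Sc2ccccc2)cc1[C@@H]3CC(=C)C(=O)O3
F2 | step 7 | (2E)-7-{2-[(2S)-4-methylidene-5-oxooxolan-2-yl]-4-[4-methyl-5-oxo-4-(phenylsulfanyl)-4,5-dihydrofuran-3-yl]-1H-pyrrol-1-yl}hept-2-enal | O=C/C=C/CCCCn1cc(C2=COC(=O)C2(C)Sc2ccccc2)cc1[C@@H]3CC(=C)C(=O)O3
F3 | step 7 | pentacyclic sulfide aldehyde: compound 15 carrying a phenylsulfanyl group on C13 in place of hydrogen | O=C[C@H]1[C@H]2OC(=O)C(C)(Sc3ccccc3)[C@H]2c2cc([C@@H]3CC(=C)C(=O)O3)n3c2[C@@H]1CCCC3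
F4 | step 7 | pentacyclic vinyl sulfide: compound 16 carrying a phenylsulfanyl group on C13 in place of hydrogen | C=C[C@H]1[C@H]2OC(=O)C(C)(Sc3ccccc3)[C@H]2c2cc([C@@H]3CC(=C)C(=O)O3)n3c2[C@@H]1CCCC3
F5 | step 6 | (2E)-7-{2-[(2S)-4-methylidene-5-oxooxolan-2-yl]-4-(4-methyl-5-oxo-2,5-dihydrofuran-3-yl)-1H-pyrrol-1-yl}hept-2-enal | O=C/C=C/CCCCn1cc(C2=C(C)C(=O)OC2)cc1[C@@H]3CC(=C)C(=O)O3
F6 | step 4 | ethyl 4-[1-(hex-5-en-1-yl)-4-(4-methyl-5-oxo-2,5-dihydrofuran-3-yl)-1H-pyrrol-2-yl]-4-hydroxy-2-methylidenebutanoate (racemic) | C=CCCCCn1cc(C2=C(C)C(=O)OC2)cc1C(O)CC(=C)C(=O)OCC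
F7 | step 4 | ethyl 4-[1-(hex-5-en-1-yl)-4-(4-methyl-5-oxo-2,5-dihydrofuran-3-yl)-1H-pyrrol-2-yl]-2-methylidene-4-oxobutanoate | C=CCCCCn1cc(C2=C(C)C(=O)OC2)cc1C(=O)CC(=C)C(=O)OCC
F8 | step 4 | ethyl (4S)-4-[1-(hex-5-en-1-yl)-4-(4-methyl-5-oxo-2,5-dihydrofuran-3-yl)-1H-pyrrol-2-yl]-4-hydroxy-2-methylidenebutanoate | C=CCCCCn1cc(C2=C(C)C(=O)OC2)cc1[C@@H](O)CC(=C)C(=O)OCC
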